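**Retrosynthetic overview** (carbons numbered along the C20 acid chain, C1 = lactone carbonyl)
1. Target ⇐ hydrolysis of a C9/C11 ethylidene acetal on the finished lactone.
2. Dihydropyranone (second and last ring) ⇐ C5–O bond and C2=C3 in one annulation of a δ-hydroxy enal with a phosphonioacetate (carboxylate oxa-Michael, then intramolecular Wittig); C5 is set here.
3. That enal ⇐ cross-metathesis of a homoallylic alcohol with crotonaldehyde; C7 ⇐ allylboration of a C7 aldehyde.
4. C7 aldehyde carrying a 1,3-dioxane (first ring, temporary) ⇐ C9–O bond by hemiacetal oxa-Michael of a δ-hydroxy enal with acetaldehyde; C9 is set from C11.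
5. δ-Hydroxy enal ⇐ cross-metathesis of (R)-tridec-1-en-4-ol ⇐ allylboration of decanal (C11).

Assumption: both antipodes of B-allyldiisopinocampheylborane (1 M in pentane) and (carboxymethyl)triphenylphosphonium chloride are bought.

**Step 1**
Reactants: 1 decanal; 2 (−)-B-allyldiisopinocampheylborane, (−)-Ipc2B(allyl), Ipc groups from (+)-α-pinene
Product: 4 (4R)-tridec-1-en-4-ol, via borinate ester 3 (not isolated)
Conditions: 2 (1.2 equiv), Et2O, −78 °C; then 3 M NaOH, 30% H2O2, 0 → 23 °C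
Reagents that add atoms: none
Why: Brown asymmetric allylboration; the reagent from (+)-α-pinene delivers allyl to the Si face of the aldehyde through a chair six-membered transition state, which sets C11 as R, and basic peroxide cleaves the borinate.

**Step 2**
Reactants: 4 (4R)-tridec-1-en-4-ol; 5 (E)-but-2-enal (crotonaldehyde)
Product: 6 (2E,5R)-5-hydroxytetradec-2-enal
Conditions: 5 (5 equiv), second-generation Hoveyda–Grubbs catalyst [RuCl2(H2IMes)(=CH-C6H4-2-OiPr)] (3 mol%), CH2Cl2, 40 °C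
Reagents that add atoms: none
Why: Olefin cross-metathesis of a terminal homoallylic alcohol with excess electron-poor crotonaldehyde gives the E-enal selectively; no stereocentre is touched.

**Step 3**
Reactants: 6 (2E,5R)-5-hydroxytetradec-2-enal; 7 acetaldehyde
Product: 9 2-[(2R,4R,6R)-2-methyl-6-nonyl-1,3-dioxan-4-yl]acetaldehyde, via acetaldehyde hemiacetal 8 (not isolated)
Conditions: 7 (10 equiv), Bi(NO3)3·5H2O (10 mol%), CH2Cl2, 23 °C
Reagents that add atoms: none
Why: Bismuth nitrate-mediated two-component hemiacetal/oxa-Michael reaction (Evans-type tethered etherification); the hemiacetal oxygen adds reversibly to C9 and the all-equatorial 2,4,6-cis-dioxane is the thermodynamic product, so the new C9–O bond is syn to C11–O.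

**Step 4**
Reactants: 9 2-[(2R,4R,6R)-2-methyl-6-nonyl-1,3-dioxan-4-yl]acetaldehyde; 10 (+)-B-allyldiisopinocampheylborane, (+)-Ipc2B(allyl), Ipc groups from (−)-α-pinene
Product: 12 (2R)-1-[(2R,4S,6R)-2-methyl-6-nonyl-1,3-dioxan-4-yl]pent-4-en-2-ol, via borinate ester 11 (not isolated)
Conditions: 10 (1.3 equiv), Et2O, −78 °C; then 3 M NaOH, 30% H2O2, 0 → 23 °C
Reagents that add atoms: none
Why: Brown allylboration under reagent control; the antipodal reagent delivers allyl to the Re face and sets the C7 carbinol anti to the C9 oxygen (R descriptor at this stage, S in the target after the priority change), and the acetal is inert to borane and basic peroxide.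

**Step 5**
Reactants: 12 (2R)-1-[(2R,4S,6R)-2-methyl-6-nonyl-1,3-dioxan-4-yl]pent-4-en-2-ol; 5 (E)-but-2-enal
Product: 13 (2E,5R)-5-hydroxy-6-[(2R,4S,6R)-2-methyl-6-nonyl-1,3-dioxan-4-yl]hex-2-enal
Conditions: 5 (5 equiv), second-generation Hoveyda–Grubbs catalyst [RuCl2(H2IMes)(=CH-C6H4-2-OiPr)] (3 mol%), CH2Cl2, 40 °C
Reagents that add atoms: none
Why: Olefin cross-metathesis as in step 2; the free secondary alcohol and the acetal are tolerated and the E-enal forms.

**Step 6**
Reactants: 13 (2E,5R)-5-hydroxy-6-[(2R,4S,6R)-2-methyl-6-nonyl-1,3-dioxan-4-yl]hex-2-enal; 14 (carboxymethyl)triphenylphosphonium chloride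
Product: 17 (6S)-6-{(2S)-2-hydroxy-3-[(2R,4S,6R)-2-methyl-6-nonyl-1,3-dioxan-4-yl]propyl}-5,6-dihydro-2H-pyran-2-one, via phosphonioacetate betaine 15 (not isolated), via ester ylide aldehyde 16 (not isolated)
Conditions: 14 (1.5 equiv), iPr2NEt (1.5 equiv), (S)-2-{bis[3,5-bis(trifluoromethyl)phenyl](trimethylsilyloxy)methyl}pyrrolidine (20 mol%), PhCO2H (20 mol%), CHCl3 (0.05 M), 0 → 23 °C
Reagents that add atoms: none
Why: Proposed new method: an iminium-triggered carboxylate oxa-Michael/intramolecular Wittig annulation. The (S)-diarylprolinol silyl ether turns enal 13 into an E-iminium ion whose aryl(silyloxy)methyl arm blocks one face, so the carboxylate oxygen of betaine 15 adds to the open Re face of C5 and fixes it as S, anti to C7–OH, under catalyst control. After hydrolysis the CH2 of the adduct lies between P+ and an ester carbonyl (pKa about 9, against roughly 18 for the unreacted betaine), so only the adduct is ylidised by the amine. Ylide 16 then closes on its own aldehyde (six-membered ring, Z alkene by ring constraint), which makes the otherwise reversible carboxylate addition irreversible and forms the C5–O bond, C2=C3 and the lactone in one flask. The closest known reactions are the iminium-catalysed oxa-Michael addition of oximes to enals and the acylation/intramolecular Wittig lactonisation of hydroxy aldehydes with Ph3P=C=C=O.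

**Step 7**
Reactants: 17 (6S)-6-{(2S)-2-hydroxy-3-[(2R,4S,6R)-2-methyl-6-nonyl-1,3-dioxan-4-yl]propyl}-5,6-dihydro-2H-pyran-2-one
Product: 18 (6S)-6-[(2S,4R,6R)-2,4,6-trihydroxypentadecyl]-5,6-dihydro-2H-pyran-2-one
Conditions: 2 M aq. HCl/THF (1:1), 40 °C, N2 sweep
Reagents that add atoms: none
Why: Acid-catalysed acetal hydrolysis; acetaldehyde is swept out, no bond to a stereocentre is broken, and the unsaturated δ-lactone tolerates aqueous acid (any opened hydroxy acid recloses to the six-membered lactone).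

**Compound list**
1 | decanal | CCCCCCCCCC=O | starting material
2 | (−)-B-allyldiisopinocampheylborane, Ipc groups from (+)-α-pinene | C=CCB([C@@H]1C[C@@H]2C[C@H]([C@H]1C)C2(C)C)[C@@H]1C[C@@H]2C[C@H]([C@H]1C)C2(C)C | starting material
3 | (4R)-tridec-1-en-4-yl diisopinocampheylborinate, Ipc groups from (+)-α-pinene (not isolated) | CCCCCCCCC[C@@H](OB([C@@H]1C[C@@H]2C[C@H]([C@H]1C)C2(C)C)[C@@H]1C[C@@H]2C[C@H]([C@H]1C)C2(C)C)CC=C | intermediate
4 | (4R)-tridec-1-en-4-ol | CCCCCCCCC[C@@H](O)CC=C | intermediate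
5 | (E)-but-2-enal (crotonaldehyde) | C/C=C/C=O | starting material
6 | (2E,5R)-5-hydroxytetradec-2-enal | CCCCCCCCC[C@@H](O)C/C=C/C=O | intermediate
7 | acetaldehyde | CC=O | starting material
8 | (2E,5R)-5-(1-hydroxyethoxy)tetradec-2-enal, hemiacetal, both epimers at the new carbon (not isolated) | CCCCCCCCC[C@@H](OC(C)O)C/C=C/C=O | intermediate
9 | 2-[(2R,4R,6R)-2-methyl-6-nonyl-1,3-dioxan-4-yl]acetaldehyde, all-cis dioxane | CCCCCCCCC[C@@H]1C[C@H](CC=O)O[C@H](C)O1 | intermediate
10 | (+)-B-allyldiisopinocampheylborane, Ipc groups from (−)-α-pinene | C=CCB([C@H]1C[C@H]2C[C@@H]([C@@H]1C)C2(C)C)[C@H]1C[C@H]2C[C@@H]([C@@H]1C)C2(C)C | starting material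
11 | (2R)-1-[(2R,4S,6R)-2-methyl-6-nonyl-1,3-dioxan-4-yl]pent-4-en-2-yl diisopinocampheylborinate, Ipc groups from (−)-α-pinene (not isolated) | CCCCCCCCC[C@@H]1C[C@H](C[C@H](OB([C@H]2C[C@H]3C[C@@H]([C@@H]2C)C3(C)C)[C@H]2C[C@H]3C[C@@H]([C@@H]2C)C3(C)C)CC=C)O[C@H](C)O1 | intermediate
12 | (2R)-1-[(2R,4S,6R)-2-methyl-6-nonyl-1,3-dioxan-4-yl]pent-4-en-2-ol | CCCCCCCCC[C@@H]1C[C@H](C[C@H](O)CC=C)O[C@H](C)O1 | intermediate
13 | (2E,5R)-5-hydroxy-6-[(2R,4S,6R)-2-methyl-6-nonyl-1,3-dioxan-4-yl]hex-2-enal | CCCCCCCCC[C@@H]1C[C@H](C[C@H](O)C/C=C/C=O)O[C@H](C)O1 | intermediate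
14 | (carboxymethyl)triphenylphosphonium chloride | OC(=O)C[P+](c1ccccc1)(c1ccccc1)c1ccccc1.[Cl-] | starting material
15 | 2-(triphenylphosphonio)acetate, betaine (not isolated) | [O-]C(=O)C[P+](c1ccccc1)(c1ccccc1)c1ccccc1 | intermediate
16 | (3R,5S)-5-hydroxy-6-[(2R,4S,6R)-2-methyl-6-nonyl-1,3-dioxan-4-yl]-1-oxohexan-3-yl (triphenyl-λ5-phosphanylidene)acetate (not isolated) | CCCCCCCCC[C@@H]1C[C@H](C[C@H](O)C[C@H](CC=O)OC(=O)C=P(c2ccccc2)(c2ccccc2)c2ccccc2)O[C@H](C)O1 | intermediate
17 | (6S)-6-{(2S)-2-hydroxy-3-[(2R,4S,6R)-2-methyl-6-nonyl-1,3-dioxan-4-yl]propyl}-5,6-dihydro-2H-pyran-2-one | CCCCCCCCC[C@@H]1C[C@H](C[C@H](O)C[C@@H]2CC=CC(=O)O2)O[C@H](C)O1 | intermediate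
18 | (6S)-6-[(2S,4R,6R)-2,4,6-trihydroxypentadecyl]-5,6-dihydro-2H-pyran-2-one | CCCCCCCCC[C@@H](O)C[C@@H](O)C[C@H](O)C[C@@H]1CC=CC(=O)O1 | target

**Totals**
Total steps: 7. Longest linear sequence: 7 (decanal 1 to 18).

**Three steps most likely to fail**

Step 6 (the new annulation). The carboxylate may add too slowly, the adduct may revert before ylide closure (loss of catalyst control at C5), the free C7 hydroxyl may reversibly mask the new aldehyde, or 15 may decarboxylate. The fallback uses known chemistry only, sets out from 12 and comes back at 18. Silylation of 12 (TBSOTf, 2,6-lutidine) gives the tert-butyldimethylsilyl ether F1. Ozonolysis (O3, CH2Cl2, −78 °C) passes through the secondary ozonide F2, and PPh3 reduces it to the silyloxy aldehyde F3. Allylboration with 2 (Si face) passes through the borinate F4 and gives, after NaOH/H2O2, the homoallylic alcohol F5 with the C5 carbinol anti to C7. Acryloyl chloride, Et3N and DMAP give the acrylate F6. Ring-closing metathesis with second-generation Grubbs catalyst [RuCl2(PCy3)(H2IMes)(=CHPh)] in CH2Cl2 at 40 °C gives the silyl-protected lactone F7. The aqueous HCl/THF of step 7 then removes the silyl ether and the acetal to give 18.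

Step 7 (acetal removal next to the lactone). The ethylidene dioxane is robust, and the acid strength needed may hydrate or open the unsaturated lactone. The fallback changes the protecting groups before the lactone exists; it sets out from 12 and comes back at 18. Hydrolysis of 12 (2 M HCl, THF, 50 °C) gives the triol (4R,6R,8R)-heptadec-1-ene-4,6,8-triol F8. TESOTf and 2,6-lutidine give the tris(triethylsilyl) ether F9. Cross-metathesis with 5 as in step 5 gives the silylated enal F10. The step 6 annulation (through 15 and the ester ylide aldehyde F11) gives the tris(triethylsilyl) lactone F12. HF·pyridine in THF/pyridine at 0 °C then frees 18 under conditions the lactone tolerates well.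

Step 3 (hemiacetal oxa-Michael with two enolisable aldehydes). Acetaldehyde self-condensation or retro-oxa-Michael of the β-alkoxy aldehyde 9 could erode yield. The fallback sets out from 4 and comes back at 9, still forming the C9–O bond through a hemiacetal but on an unactivated alkene. Compound 4 with acetaldehyde, HgClOAc and Yb(OTf)3 (cat.) in THF at 0 °C forms the hemiacetal F13, which undergoes oxymercuration to the syn organomercurial chloro{[(2R,4R,6R)-2-methyl-6-nonyl-1,3-dioxan-4-yl]methyl}mercury F14. Rhodium-catalysed formylation (Rh(acac)(CO)2, tris(2-tert-butylphenyl) phosphite, DABCO, CO/H2 1:1, 35 bar, EtOAc, 50 °C) then gives 9.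

**Further compounds**
F1 | step 6 | tert-butyldimethylsilyl ether of 12 (configurations as in 12) | CCCCCCCCC[C@@H]1C[C@H](C[C@H](O[Si](C)(C)C(C)(C)C)CC=C)O[C@H](C)O1
F2 | step 6 | secondary ozonide (1,2,4-trioxolane) of F1, not isolated | CCCCCCCCC[C@@H]1C[C@H](C[C@H](O[Si](C)(C)C(C)(C)C)CC2OCOO2)O[C@H](C)O1
F3 | step 6 | 3-(tert-butyldimethylsilyloxy)-4-[(2R,4R,6R)-2-methyl-6-nonyl-1,3-dioxan-4-yl]butanal, C3 configured as C7 of 12 | CCCCCCCCC[C@@H]1C[C@H](C[C@H](O[Si](C)(C)C(C)(C)C)CC=O)O[C@H](C)O1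
F4 | step 6 | diisopinocampheylborinate of F5, Ipc groups from (+)-α-pinene, not isolated | CCCCCCCCC[C@@H]1C[C@H](C[C@H](O[Si](C)(C)C(C)(C)C)C[C@@H](OB([C@@H]2C[C@@H]3C[C@H]([C@H]2C)C3(C)C)[C@@H]2C[C@@H]3C[C@H]([C@H]2C)C3(C)C)CC=C)O[C@H](C)O1
F5 | step 6 | homoallylic alcohol, 6-(tert-butyldimethylsilyloxy)-7-(dioxanyl)hept-1-en-4-ol with the 4-OH anti to the 6-silyloxy group | CCCCCCCCC[C@@H]1C[C@H](C[C@H](O[Si](C)(C)C(C)(C)C)C[C@@H](O)CC=C)O[C@H](C)O1
F6 | step 6 | acrylate ester of F5 | CCCCCCCCC[C@@H]1C[C@H](C[C@H](O[Si](C)(C)C(C)(C)C)C[C@@H](OC(=O)C=C)CC=C)O[C@H](C)O1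
F7 | step 6 | tert-butyldimethylsilyl ether of 17 | CCCCCCCCC[C@@H]1C[C@H](C[C@H](O[Si](C)(C)C(C)(C)C)C[C@@H]2CC=CC(=O)O2)O[C@H](C)O1
F8 | step 7 | (4R,6R,8R)-heptadec-1-ene-4,6,8-triol | CCCCCCCCC[C@@H](O)C[C@@H](O)C[C@H](O)CC=C
F9 | step 7 | tris(triethylsilyl) ether of F8 | CCCCCCCCC[C@@H](O[Si](CC)(CC)CC)C[C@@H](O[Si](CC)(CC)CC)C[C@H](O[Si](CC)(CC)CC)CC=C
F10 | step 7 | (2E)-5,7,9-tris(triethylsilyloxy)octadec-2-enal, configurations as in F8 | CCCCCCCCC[C@@H](O[Si](CC)(CC)CC)C[C@@H](O[Si](CC)(CC)CC)C[C@H](O[Si](CC)(CC)CC)C/C=C/C=O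
F11 | step 7 | ester ylide aldehyde from F10 and 15, the silylated analogue of 16, not isolated | CCCCCCCCC[C@@H](O[Si](CC)(CC)CC)C[C@@H](O[Si](CC)(CC)CC)C[C@H](O[Si](CC)(CC)CC)C[C@H](CC=O)OC(=O)C=P(c1ccccc1)(c1ccccc1)c1ccccc1
F12 | step 7 | tris(triethylsilyl) ether of 18 | CCCCCCCCC[C@@H](O[Si](CC)(CC)CC)C[C@@H](O[Si](CC)(CC)CC)C[C@H](O[Si](CC)(CC)CC)C[C@@H]1CC=CC(=O)O1
F13 | step 3 | acetaldehyde hemiacetal of 4, not isolated | CCCCCCCCC[C@@H](OC(C)O)CC=C
F14 | step 3 | chloro{[(2R,4R,6R)-2-methyl-6-nonyl-1,3-dioxan-4-yl]methyl}mercury, all-cis dioxane | CCCCCCCCC[C@@H]1C[C@H](C[Hg]Cl)O[C@H](C)O1
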